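**Retrosynthetic overview**

1. The target is 1-(4-hydroxy-3-methoxyphenyl)hexadecane-3,5-dione, numbered from C1 (benzylic carbon) to C16 (terminal methyl). The strategy rests on the C3/C5 1,3-diketone, in which the C5 carbonyl lies between the C4 methylene and the unbranched primary undecyl chain C6–C16.
2. The C3 carbonyl is traced back to the ynone C3≡C4–C5(=O), because amine addition followed by hydrolysis can place oxygen only at C3.
3. Key disconnection: C5–C6 and C4–C5 are cut together, so that C5 comes from carbon monoxide, C6–C16 from 1-iodoundecane and C1–C4 with the arene from a terminal alkyne.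
4. The alkyne comes from zingerone by phenol protection as the methoxymethyl ether and conversion of the methyl ketone into the alkyne.
5. No ring is formed at any stage; the only ring, the guaiacol arene, is carried through from zingerone, and there is no stereocentre.

Key step: step 3

Remark on the chemistry: the target is drawn as the diketone, although it should exist largely as its hydrogen-bonded enol.

**Route**

Step 1
Reactants: 1 zingerone
Product: 2 4-[3-methoxy-4-(methoxymethoxy)phenyl]butan-2-one
Conditions: MOMCl, iPr2NEt, CH2Cl2, 0 °C → rt
Reagents that add atoms: chloromethyl methyl ether, COCCl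
Why: Williamson-type O-alkylation of the phenol with the reactive α-chloro ether under amine base should be fast and leave the enolisable ketone untouched, and the acetal removes the O–H bond that would otherwise consume base in step 2 and donate hydrogen to radicals in step 3.

Step 2
Reactants: 2 4-[3-methoxy-4-(methoxymethoxy)phenyl]butan-2-one
Product: 6 4-(but-3-yn-1-yl)-2-methoxy-1-(methoxymethoxy)benzene, via lithium enolate 3 (not isolated), via enol phosphate 4 (not isolated), via lithium acetylide 5 (not isolated)
Conditions: LiN(iPr)2 (1.05 equiv), THF, −78 °C; ClP(O)(OEt)2, −78 °C → rt; then LiN(iPr)2 (2.3 equiv), THF, −78 °C → rt; aq. NH4Cl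
Reagents that add atoms: none
Why: This is the Negishi methyl ketone-to-alkyne sequence, in which the hindered amide base at −78 °C deprotonates the less hindered methyl group (kinetic enolate), O-phosphorylation fixes that regiochemistry, and E2 loss of diethyl phosphate from the 1,1-disubstituted enol phosphate with excess base gives the alkyne, which is held as its acetylide until the quench and so should not isomerise to the allene.

Step 3
Reactants: 6 4-(but-3-yn-1-yl)-2-methoxy-1-(methoxymethoxy)benzene; 7 1-iodoundecane; 8 carbon monoxide
Product: 9 1-[3-methoxy-4-(methoxymethoxy)phenyl]hexadec-3-yn-5-one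
Conditions: PdCl2(PPh3)2 (5 mol %), Et3N, CO (45 atm), benzene/H2O, hν (xenon lamp, Pyrex), rt
Reagents that add atoms: none
Why: Photoexcited zerovalent palladium, formed in the flask from PdCl2(PPh3)2, should transfer one electron to 7 to give the undecyl radical and a monovalent palladium iodide; the radical captures CO to give the dodecanoyl radical (C5–C6 bond), which recombines with palladium to an acyl complex of divalent palladium. The alkyne, deprotonated by triethylamine, is transferred to that complex, and reductive elimination forms the C4–C5 bond and returns zerovalent palladium. The closest known reaction type is the palladium- and light-induced carbonylative Sonogashira (three-component) coupling of unactivated alkyl iodides, CO and terminal alkynes to alkyl alkynyl ketones. No ring is closed and no stereocentre is created. The step needs chemoselectivity: CO capture by the primary radical must outrun hydrogen abstraction, radical addition to the alkyne and direct alkyl–alkynyl coupling, and this is secured by the CO pressure, by the unbranched radical having no cyclisation or fragmentation path, by the slow decarbonylation of a primary acyl radical and by the etherified phenol offering no O–H hydrogen donor. The arene and its acetal are remote from the reacting carbons and should not absorb the Pyrex-filtered light.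

Step 4
Reactants: 9 1-[3-methoxy-4-(methoxymethoxy)phenyl]hexadec-3-yn-5-one
Product: 11 1-[3-methoxy-4-(methoxymethoxy)phenyl]hexadecane-3,5-dione, via enaminone 10 (not isolated)
Conditions: pyrrolidine (1.2 equiv), THF, 0 °C → rt; then 1 M aq. HCl, rt
Reagents that add atoms: water, O
Why: In this aza-Michael addition the polarised ynone can accept the amine only at C3, β to the C5 carbonyl, giving the vinylogous amide 10 (expected E, geometry without consequence), whose C-protonation and iminium hydrolysis in dilute acid at room temperature should deliver the C3 carbonyl while the aryl methoxymethyl ether survives and the amine is washed out as its salt before any formaldehyde equivalent is released.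

Step 5
Reactants: 11 1-[3-methoxy-4-(methoxymethoxy)phenyl]hexadecane-3,5-dione
Product: 12 [12]-gingerdione, 1-(4-hydroxy-3-methoxyphenyl)hexadecane-3,5-dione
Conditions: conc. HCl (cat.), MeOH, 40 °C
Reagents that add atoms: none
Why: In this acid-catalysed transacetalisation the protonated acetal releases the phenol and a methoxymethyl cation that the solvent methanol traps as volatile dimethoxymethane, so that no free formaldehyde should meet the enolised β-diketone or the electron-rich ring, and the β-diketone itself is stable to dilute acid.

**Compound list**

1 | zingerone, 4-(4-hydroxy-3-methoxyphenyl)butan-2-one | CC(=O)CCc1ccc(O)c(OC)c1 | starting material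
2 | 4-[3-methoxy-4-(methoxymethoxy)phenyl]butan-2-one | CC(=O)CCc1ccc(OCOC)c(OC)c1 | intermediate
3 | lithium 4-[3-methoxy-4-(methoxymethoxy)phenyl]but-1-en-2-olate (lithium enolate) | C=C(O[Li])CCc1ccc(OCOC)c(OC)c1 | intermediate
4 | diethyl 4-[3-methoxy-4-(methoxymethoxy)phenyl]but-1-en-2-yl phosphate (enol phosphate) | C=C(CCc1ccc(OCOC)c(OC)c1)OP(=O)(OCC)OCC | intermediate
5 | {4-[3-methoxy-4-(methoxymethoxy)phenyl]but-1-yn-1-yl}lithium (lithium acetylide) | [Li]C#CCCc1ccc(OCOC)c(OC)c1 | intermediate
6 | 4-(but-3-yn-1-yl)-2-methoxy-1-(methoxymethoxy)benzene | C#CCCc1ccc(OCOC)c(OC)c1 | intermediate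
7 | 1-iodoundecane | CCCCCCCCCCCI | starting material
8 | carbon monoxide | [C-]#[O+] | starting material
9 | 1-[3-methoxy-4-(methoxymethoxy)phenyl]hexadec-3-yn-5-one | CCCCCCCCCCCC(=O)C#CCCc1ccc(OCOC)c(OC)c1 | intermediate
10 | (E)-1-[3-methoxy-4-(methoxymethoxy)phenyl]-3-(pyrrolidin-1-yl)hexadec-3-en-5-one (enaminone) | CCCCCCCCCCCC(=O)/C=C(/N1CCCC1)CCc1ccc(OCOC)c(OC)c1 | intermediate
11 | 1-[3-methoxy-4-(methoxymethoxy)phenyl]hexadecane-3,5-dione | CCCCCCCCCCCC(=O)CC(=O)CCc1ccc(OCOC)c(OC)c1 | intermediate
12 | [12]-gingerdione, 1-(4-hydroxy-3-methoxyphenyl)hexadecane-3,5-dione | CCCCCCCCCCCC(=O)CC(=O)CCc1ccc(O)c(OC)c1 | target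

**Step count**

Total step count: 5. Longest linear sequence: 5 steps (1 → 2 → 6 → 9 → 11 → 12).

**Steps most likely to fail**

Step 3 (key step). The undecyl radical may be reduced or may add to the alkyne before it captures CO, direct alkyl–alkynyl coupling may compete, or the acylpalladium species may be intercepted by water before the alkynyl group is transferred. The fallback sets out from 6 and comes back to the route at 9. Alkyne 6 is deprotonated with n-BuLi in THF at −78 °C, which regenerates acetylide 5, and dodecanal is added to give the racemic propargylic alcohol 1-[3-methoxy-4-(methoxymethoxy)phenyl]hexadec-3-yn-5-ol F1. Oxidation of the propargylic alcohol with MnO2 in CH2Cl2 at room temperature should then give ynone 9. This replaces the radical carbonylation by polar 1,2-addition and oxidation.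

Step 2. Enolisation may partly take place towards the internal methylene, so that elimination leads to allene or internal alkyne, or the terminal alkyne may isomerise under the excess base. The fallback sets out from 2 and comes back to the route at 6, and avoids enolate regiochemistry altogether. Haloform degradation of the methyl ketone with aqueous NaOCl and NaOH in dioxane at 0 °C → rt, followed by a Na2SO3 quench and careful acidification to about pH 4, should give 3-[3-methoxy-4-(methoxymethoxy)phenyl]propanoic acid F2. Reduction with LiAlH4 in THF gives 3-[3-methoxy-4-(methoxymethoxy)phenyl]propan-1-ol F3. Oxidation with Dess–Martin periodinane and NaHCO3 in CH2Cl2 gives 3-[3-methoxy-4-(methoxymethoxy)phenyl]propanal F4. Seyferth–Gilbert homologation with the Ohira–Bestmann reagent, dimethyl (1-diazo-2-oxopropyl)phosphonate, and K2CO3 in MeOH at room temperature should then give alkyne 6.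

Step 5. During cleavage of the acetal the methoxymethyl cation or formaldehyde may be captured by the enolised β-diketone at C4 or by the electron-rich ring, or the diketone may be partly converted into a vinylogous ester in acidic methanol. The fallback sets out from 9 and comes back to the route at 12, and removes the acetal before the 1,3-diketone exists. Ynone 9 is treated with catalytic conc. HCl in MeOH at room temperature to give 1-(4-hydroxy-3-methoxyphenyl)hexadec-3-yn-5-one F5. Excess pyrrolidine in THF should then add at C3 to give (E)-1-(4-hydroxy-3-methoxyphenyl)-3-(pyrrolidin-1-yl)hexadec-3-en-5-one F6. Hydrolysis with 1 M aq. HCl at room temperature gives target 12.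

**Further compounds**

F1 | step 3 | 1-[3-methoxy-4-(methoxymethoxy)phenyl]hexadec-3-yn-5-ol (racemic) | CCCCCCCCCCCC(O)C#CCCc1ccc(OCOC)c(OC)c1
F2 | step 2 | 3-[3-methoxy-4-(methoxymethoxy)phenyl]propanoic acid | OC(=O)CCc1ccc(OCOC)c(OC)c1
F3 | step 2 | 3-[3-methoxy-4-(methoxymethoxy)phenyl]propan-1-ol | OCCCc1ccc(OCOC)c(OC)c1
F4 | step 2 | 3-[3-methoxy-4-(methoxymethoxy)phenyl]propanal | O=CCCc1ccc(OCOC)c(OC)c1
F5 | step 5 | 1-(4-hydroxy-3-methoxyphenyl)hexadec-3-yn-5-one | CCCCCCCCCCCC(=O)C#CCCc1ccc(O)c(OC)c1
F6 | step 5 | (E)-1-(4-hydroxy-3-methoxyphenyl)-3-(pyrrolidin-1-yl)hexadec-3-en-5-one | CCCCCCCCCCCC(=O)/C=C(/N1CCCC1)CCc1ccc(O)c(OC)c1
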